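## Retrosynthetic overview
- The carbinol is set last, by catalyst-controlled transfer hydrogenation of the 1-aroylindane. This face is also the Felkin–Anh face. The six phenols are freed one step earlier.
- The 1-aroylindane comes from an acyclic meso 2,3-diaryl-1,4-diketone. The disconnection breaks C3–C3a (Friedel–Crafts) and returns C3 to a carbonyl.
- Ring order: in one flask a dihydrofuran O-ring closes first and the indane carbocycle second. The O-ring is consumed as the carbocycle forms. The four arenes are bought.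
- The meso-diketone comes from oxidative enolate homocoupling of a deoxybenzoin, which makes the future C1–C2 bond. The deoxybenzoin comes from Pd α-arylation of 4'-methoxyacetophenone.

Assumption: the SMILES is read as (1R,2S,3R) on the indane (all-trans) and (R) at the carbinol carbon. The named catalysts are treated as purchasable.

## Route

Step 1
Reactants: 1 4'-methoxyacetophenone; 2 1-bromo-3,5-dimethoxybenzene
Product: 3 2-(3,5-dimethoxyphenyl)-1-(4-methoxyphenyl)ethan-1-one
Conditions: Pd(OAc)2 (1 mol %), XPhos (2 mol %), NaOt-Bu, toluene, 80 °C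
Reagents that add atoms: none
Why: Pd-catalysed ketone α-arylation (Buchwald–Hartwig type) couples the methyl ketone enolate with the aryl bromide, the more acidic and more hindered product enolate resists a second arylation, and no stereocentre is formed.

Step 2
Reactants: 3 2-(3,5-dimethoxyphenyl)-1-(4-methoxyphenyl)ethan-1-one (two equivalents)
Product: 6 meso-(2R,3S)-2,3-bis(3,5-dimethoxyphenyl)-1,4-bis(4-methoxyphenyl)butane-1,4-dione, via alpha-iodo ketone 4 (not isolated), via dl-diketone 5 (not isolated)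
Conditions: NaHMDS, THF, −78 °C; I2 (0.5 equiv), −78 °C → rt; then NaOEt (10 mol %), EtOH, reflux → 20 °C, filter
Reagents that add atoms: none
Why: Oxidative enolate homocoupling (α-iodination, then SN2 by a second enolate) makes the central C–C bond, and because both new stereocentres are acidic α-carbons the alkoxide slurry drains the soluble dl-isomer into the less soluble meso-isomer (crystallisation-induced diastereomer transformation), which fixes the (2R,3S) relative configuration.

Step 3
Reactants: 6 meso-(2R,3S)-2,3-bis(3,5-dimethoxyphenyl)-1,4-bis(4-methoxyphenyl)butane-1,4-dione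
Product: 9 (1R,2S,3R)-[2-(3,5-dimethoxyphenyl)-4,6-dimethoxy-3-(4-methoxyphenyl)-2,3-dihydro-1H-inden-1-yl](4-methoxyphenyl)methanone, via hydroxy ketone 7 (not isolated), via cis-dihydrofuran 8 (not isolated)
Conditions: (S,S)-Ts-DENEB (oxo-tethered Ru–TsDPEN, 1 mol %), HCO2H/Et3N 5:2, CH2Cl2, 30 °C; then TFA, −20 → 0 °C
Reagents that add atoms: none
Why: Proposed new method: the (S,S)-Noyori–Ikariya catalyst makes (S)-aryl carbinols, and only the carbonyl next to the (S)-α-carbon of meso-6 can take hydride on that face in a Felkin–Anh sense (anti to the α-aryl group), so this enantiotopic-carbonyl-selective transfer hydrogenation decides which α-carbon becomes C2 (S) while the mismatched second ketone survives (a wrongly reduced mono-alcohol keeps a matched ketone and is drained to the diol, which raises ee); TFA then cyclodehydrates 7 to the strained cis-dihydrofuran 8, C-protonation of its enol ether turns the ketone into a leaving group, and the p-anisyl cation is captured irreversibly by the ortho/para-activated carbon of the neighbouring 3,5-dimethoxyphenyl ring (intramolecular Friedel–Crafts alkylation), which sets C3 trans to the C2 aryl group, with C1 settling trans under Curtin–Hammett and thermodynamic control; the closest known reaction types are ATH desymmetrisation of meso-diketones, ATH with dynamic kinetic resolution of α-branched aryl ketones, acid ionisation of 2-aryl-2,3-dihydrofurans (reverse Cloke–Wilson manifold) and cationic indane closures of p-alkoxybenzyl cations.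

Step 4
Reactants: 9 (1R,2S,3R)-[2-(3,5-dimethoxyphenyl)-4,6-dimethoxy-3-(4-methoxyphenyl)-2,3-dihydro-1H-inden-1-yl](4-methoxyphenyl)methanone
Product: 10 (1R,2S,3R)-[2-(3,5-dihydroxyphenyl)-4,6-dihydroxy-3-(4-hydroxyphenyl)-2,3-dihydro-1H-inden-1-yl](4-hydroxyphenyl)methanone
Conditions: BBr3 (12 equiv), CH2Cl2, −78 °C → rt; MeOH/H2O quench
Reagents that add atoms: none
Why: Lewis-acid aryl methyl ether cleavage (BBr3 demethylation) removes all six methyl groups and leaves the aryl ketone and the three C–H stereocentres untouched, because C1 is the only epimerisable centre and already sits trans (the thermodynamic arrangement), and that trans geometry keeps the activated carbonyl out of reach of the C2 aryl ring.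

Step 5
Reactants: 10 (1R,2S,3R)-[2-(3,5-dihydroxyphenyl)-4,6-dihydroxy-3-(4-hydroxyphenyl)-2,3-dihydro-1H-inden-1-yl](4-hydroxyphenyl)methanone
Product: 11 (1R,2S,3R)-2-(3,5-dihydroxyphenyl)-1-[(R)-hydroxy(4-hydroxyphenyl)methyl]-3-(4-hydroxyphenyl)-2,3-dihydro-1H-indene-4,6-diol
Conditions: (R,R)-Ts-DENEB (2 mol %), HCO2H/Et3N 1:1, MeOH, 30 °C
Reagents that add atoms: none
Why: In Noyori–Ikariya asymmetric transfer hydrogenation the (R,R)-catalyst turns aryl ketones into (R)-aryl carbinols (same CIP order O > aryl > alkyl as for acetophenone), and this face is also the Felkin–Anh face of 10 (attack anti to the C1–C7a aryl bond of the (1R)-centre), so reagent and substrate control are matched for the (R)-carbinol while the near-neutral medium spares the labile p-hydroxybenzylic alcohol.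

## Compound list
1 | 4'-methoxyacetophenone | CC(=O)c1ccc(OC)cc1 | starting material
2 | 1-bromo-3,5-dimethoxybenzene | COc1cc(Br)cc(OC)c1 | starting material
3 | 2-(3,5-dimethoxyphenyl)-1-(4-methoxyphenyl)ethan-1-one | COc1ccc(cc1)C(=O)Cc1cc(OC)cc(OC)c1 | intermediate
4 | 2-(3,5-dimethoxyphenyl)-2-iodo-1-(4-methoxyphenyl)ethan-1-one (racemic, not isolated) | COc1ccc(cc1)C(=O)C(I)c1cc(OC)cc(OC)c1 | intermediate
5 | rac-(2R,3R)-2,3-bis(3,5-dimethoxyphenyl)-1,4-bis(4-methoxyphenyl)butane-1,4-dione (dl-isomer, one enantiomer drawn, not isolated) | COc1ccc(cc1)C(=O)[C@@H](c1cc(OC)cc(OC)c1)[C@H](c1cc(OC)cc(OC)c1)C(=O)c1ccc(OC)cc1 | intermediate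
6 | meso-(2R,3S)-2,3-bis(3,5-dimethoxyphenyl)-1,4-bis(4-methoxyphenyl)butane-1,4-dione | COc1ccc(cc1)C(=O)[C@@H](c1cc(OC)cc(OC)c1)[C@@H](c1cc(OC)cc(OC)c1)C(=O)c1ccc(OC)cc1 | intermediate
7 | (2R,3S,4S)-2,3-bis(3,5-dimethoxyphenyl)-4-hydroxy-1,4-bis(4-methoxyphenyl)butan-1-one (not isolated) | COc1ccc(cc1)C(=O)[C@@H](c1cc(OC)cc(OC)c1)[C@@H](c1cc(OC)cc(OC)c1)[C@H](O)c1ccc(OC)cc1 | intermediate
8 | (2S,3R)-3,4-bis(3,5-dimethoxyphenyl)-2,5-bis(4-methoxyphenyl)-2,3-dihydrofuran (2,3-cis, not isolated) | COc1ccc(cc1)C1=C(c2cc(OC)cc(OC)c2)[C@@H](c2cc(OC)cc(OC)c2)[C@H](O1)c1ccc(OC)cc1 | intermediate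
9 | (1R,2S,3R)-[2-(3,5-dimethoxyphenyl)-4,6-dimethoxy-3-(4-methoxyphenyl)-2,3-dihydro-1H-inden-1-yl](4-methoxyphenyl)methanone | COc1ccc([C@@H]2c3c(OC)cc(OC)cc3[C@H](C(=O)c3ccc(OC)cc3)[C@H]2c2cc(OC)cc(OC)c2)cc1 | intermediate
10 | (1R,2S,3R)-[2-(3,5-dihydroxyphenyl)-4,6-dihydroxy-3-(4-hydroxyphenyl)-2,3-dihydro-1H-inden-1-yl](4-hydroxyphenyl)methanone | Oc1ccc([C@@H]2c3c(O)cc(O)cc3[C@H](C(=O)c3ccc(O)cc3)[C@H]2c2cc(O)cc(O)c2)cc1 | intermediate
11 | (1R,2S,3R)-2-(3,5-dihydroxyphenyl)-1-[(R)-hydroxy(4-hydroxyphenyl)methyl]-3-(4-hydroxyphenyl)-2,3-dihydro-1H-indene-4,6-diol | Oc1ccc([C@@H]2c3c(O)cc(O)cc3[C@H]([C@@H](O)c3ccc(O)cc3)[C@H]2c2cc(O)cc(O)c2)cc1 | target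

Total step count: 5
Longest linear sequence: 5

## Steps most likely to fail

**Step 3.**
- The catalyst may not distinguish the two carbonyls well enough, which would give low ee or over-reduction to the diol.
- The amine may epimerise 6.
- E1 loss of the proton next to the cation may erode the C2 configuration.

The fallback takes the absolute configuration from an epoxide instead. It sets out from 3 and comes back at 9. Commercial (E)-3,4',5-trimethoxystilbene is epoxidised with the D-fructose-derived Shi ketone and Oxone to (2R,3R)-2-(3,5-dimethoxyphenyl)-3-(4-methoxyphenyl)oxirane F1. With BF3·OEt2 at −78 °C the activated ring carbon of 3 opens F1 at the p-anisyl carbon with inversion. This gives 2-{2-[(1R,2S)-2-(3,5-dimethoxyphenyl)-2-hydroxy-1-(4-methoxyphenyl)ethyl]-3,5-dimethoxyphenyl}-1-(4-methoxyphenyl)ethan-1-one F2. MsCl/Et3N converts it into the corresponding methanesulfonate F3. KOt-Bu then closes the five-membered ring by 5-exo-tet enolate alkylation with inversion. The two inversions map the trans-epoxide onto the trans C2/C3 pair of 9, and C1 equilibrates to trans.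

**Step 5.**
- The hindered, electron-rich p-hydroxyaryl ketone may be reduced too slowly or with poor diastereoselectivity.
- The product may ionise in the medium.

The fallback sets out from 10 and comes back at 11. TBSCl/imidazole gives the hexakis-O-(tert-butyldimethylsilyl) ether of ketone 10 F4, which is a more electrophilic ketone. DIBAL-H in toluene at −78 °C reduces it under pure substrate (Felkin–Anh) control to the hexakis-O-(tert-butyldimethylsilyl) ether of carbinol 11 F5, which can be purified on silica from its epimer. TBAF buffered with AcOH at 0 °C then releases 11.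

**Step 2.**
- The coupling may be low-yielding.
- The meso-isomer may not be the one that crystallises.

The fallback sets out from the unsorted mixture of 5 and 6 and comes back at 6. TsOH in refluxing toluene converts both diastereomers (Paal–Knorr) into 3,4-bis(3,5-dimethoxyphenyl)-2,5-bis(4-methoxyphenyl)furan F6. mCPBA opens the furan to (Z)-2,3-bis(3,5-dimethoxyphenyl)-1,4-bis(4-methoxyphenyl)but-2-ene-1,4-dione F7. Syn-hydrogenation (H2, Pd/C, EtOAc, neutral) of this cis-diaroyl alkene gives only the meso-diketone 6.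

## Further compounds
F1 | step 3 | (2R,3R)-2-(3,5-dimethoxyphenyl)-3-(4-methoxyphenyl)oxirane | COc1ccc(cc1)[C@H]1O[C@@H]1c1cc(OC)cc(OC)c1
F2 | step 3 | 2-{2-[(1R,2S)-2-(3,5-dimethoxyphenyl)-2-hydroxy-1-(4-methoxyphenyl)ethyl]-3,5-dimethoxyphenyl}-1-(4-methoxyphenyl)ethan-1-one | COc1ccc(cc1)C(=O)Cc1cc(OC)cc(OC)c1[C@@H](c1ccc(OC)cc1)[C@H](O)c1cc(OC)cc(OC)c1
F3 | step 3 | methanesulfonate of F2 | COc1ccc(cc1)C(=O)Cc1cc(OC)cc(OC)c1[C@@H](c1ccc(OC)cc1)[C@H](OS(C)(=O)=O)c1cc(OC)cc(OC)c1
F4 | step 5 | hexakis-O-(tert-butyldimethylsilyl) ether of ketone 10 | CC(C)(C)[Si](C)(C)Oc1ccc([C@@H]2c3c(O[Si](C)(C)C(C)(C)C)cc(O[Si](C)(C)C(C)(C)C)cc3[C@H](C(=O)c3ccc(O[Si](C)(C)C(C)(C)C)cc3)[C@H]2c2cc(O[Si](C)(C)C(C)(C)C)cc(O[Si](C)(C)C(C)(C)C)c2)cc1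
F5 | step 5 | hexakis-O-(tert-butyldimethylsilyl) ether of carbinol 11 | CC(C)(C)[Si](C)(C)Oc1ccc([C@@H]2c3c(O[Si](C)(C)C(C)(C)C)cc(O[Si](C)(C)C(C)(C)C)cc3[C@H]([C@@H](O)c3ccc(O[Si](C)(C)C(C)(C)C)cc3)[C@H]2c2cc(O[Si](C)(C)C(C)(C)C)cc(O[Si](C)(C)C(C)(C)C)c2)cc1
F6 | step 2 | 3,4-bis(3,5-dimethoxyphenyl)-2,5-bis(4-methoxyphenyl)furan | COc1ccc(cc1)c1oc(c2ccc(OC)cc2)c(c2cc(OC)cc(OC)c2)c1c1cc(OC)cc(OC)c1
F7 | step 2 | (Z)-2,3-bis(3,5-dimethoxyphenyl)-1,4-bis(4-methoxyphenyl)but-2-ene-1,4-dione | COc1ccc(cc1)C(=O)/C(c1cc(OC)cc(OC)c1)=C(/c1cc(OC)cc(OC)c1)C(=O)c1ccc(OC)cc1
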